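## Retrosynthetic overview

1. Target 17 comes from its 5,7-di-O-allyl ether 16; 16 comes from isoflavone 14 by 1,4-hydride addition and enantioselective hydroxylation of the resulting enolate at C3, the counterpart of the late 3-hydroxylation in the plant.
2. 14 comes from flavanone 11 by an oxidative 2,3-aryl shift (the isoflavone synthase step), triggered at the silyl enol ether so that the prenyl group is spared.
3. 11 comes from chalcone 10 by oxa-Michael closure of ring C (the chalcone isomerase step); 10 comes from ketone 9 and aldehyde 6 (Claisen–Schmidt).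
4. 6 comes from 1 and 2 (directed ortho-metalation, prenylation); 9 comes from 7 and 8 (bis-O-allylation).
5. Ring order: rings A and B are bought with 7 and 1; ring C is the only ring made (step 3) and is then reorganised from 2-aryl to 3-aryl (step 4).

Assumption: the (+)-oxaziridine (from (1S)-(+)-camphorsulfonic acid) is taken to deliver oxygen to the Re face of C3, which gives 3R, by analogy with 2-substituted 1-tetralone and 3-benzylchroman-4-one enolates; I could not confirm this sense from memory, so the first batch is assayed (chiral HPLC, CD) and the commercial (−)-antipode is used under the same conditions if the sense is opposite.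

## Route

Step 1
Reactants: 1 2,4-dimethoxybenzaldehyde; 2 prenyl bromide (1-bromo-3-methylbut-2-ene)
Product: 6 2,4-dimethoxy-3-(3-methylbut-2-en-1-yl)benzaldehyde, via lithium α-amino alkoxide 3 (not isolated), via 3-lithio α-amino alkoxide 4 (not isolated), via prenylated α-amino alkoxide 5 (not isolated)
Conditions: 1-methylpiperazine (1.1 equiv), n-BuLi (1.05 equiv), THF, −20 °C; add 1; n-BuLi (2.5 equiv), −20 °C, 4 h; 2 (3.5 equiv), −78 °C → rt; H2O
Reagents that add atoms: prenyl bromide 2, CC(C)=CCBr
Why: Comins-type in situ protection, in which lithium 4-methylpiperazin-1-ide adds to the aldehyde to give a masking α-amino alkoxide, n-BuLi then removes the C3 proton flanked by both methoxy groups (directed ortho-metalation), the aryllithium is alkylated by the primary allylic bromide (SN2), and water releases the aldehyde.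

Step 2
Reactants: 7 2,4,6-trihydroxyacetophenone; 8 allyl bromide
Product: 9 1-[2-hydroxy-4,6-bis(prop-2-en-1-yloxy)phenyl]ethan-1-one
Conditions: 8 (2.1 equiv), K2CO3 (2.2 equiv), acetone, reflux
Reagents that add atoms: allyl bromide 8, C=CCBr
Why: Williamson ether synthesis, in which the two free phenols are alkylated while the third, hydrogen-bonded to the ketone, stays unreactive under K2CO3, as is usual for phloroacetophenone.

Step 3
Reactants: 6 2,4-dimethoxy-3-(3-methylbut-2-en-1-yl)benzaldehyde; 9 1-[2-hydroxy-4,6-bis(prop-2-en-1-yloxy)phenyl]ethan-1-one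
Product: 11 (±)-5,7-bis(allyloxy)-2-[2,4-dimethoxy-3-(3-methylbut-2-en-1-yl)phenyl]chroman-4-one, via chalcone 10 (not isolated)
Conditions: KOH (10 equiv), EtOH–H2O, rt, 36 h; then AcOH to pH 6, reflux, 24 h
Reagents that add atoms: none
Why: Claisen–Schmidt condensation gives the 2'-hydroxychalcone, and in the acetate buffer the phenol closes ring C by 6-endo oxa-Michael addition as chalcone isomerase does; the C2 stereocenter is formed racemic, which is harmless because step 4 destroys it.

Step 4
Reactants: 11 (±)-5,7-bis(allyloxy)-2-[2,4-dimethoxy-3-(3-methylbut-2-en-1-yl)phenyl]chroman-4-one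
Product: 14 5,7-bis(allyloxy)-3-[2,4-dimethoxy-3-(3-methylbut-2-en-1-yl)phenyl]-4H-chromen-4-one, via silyl enol ether 12 (not isolated), via iodanyl ketone 13 (not isolated)
Conditions: TMSOTf (1.3 equiv), Et3N (2 equiv), CH2Cl2, 0 °C; pentane, filter, concentrate; PhI(OH)OTs (1.1 equiv), MeCN–CH2Cl2, −40 → 0 °C; aq NaHCO3
Reagents that add atoms: none
Why: Proposed new method: soft enolization gives a silyl enol ether that is several orders of magnitude more nucleophilic than the prenyl and allyl alkenes, so the trivalent iodine reagent attacks only C3, anti to the aryl group, and the very electron-rich 2,4-dimethoxyaryl group, antiperiplanar to the C–I bond, expels iodobenzene through a phenonium ion (2,3-aryl shift) to leave a C2 oxocarbenium ion that loses H3 to give the isoflavone; the closest known reactions are the PhI(OH)OTs-mediated oxidative 2,3-aryl migration of flavanones to isoflavones and the α-functionalization of silyl enol ethers by trivalent iodine reagents.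

Step 5
Reactants: 14 5,7-bis(allyloxy)-3-[2,4-dimethoxy-3-(3-methylbut-2-en-1-yl)phenyl]-4H-chromen-4-one
Product: 16 (3R)-5,7-bis(allyloxy)-3-hydroxy-3-[2,4-dimethoxy-3-(3-methylbut-2-en-1-yl)phenyl]chroman-4-one, via lithium enolate 15 (not isolated)
Conditions: LiBH(s-Bu)3 (1.1 equiv), THF, −78 °C, 1 h; (+)-[(8,8-dimethoxycamphoryl)sulfonyl]oxaziridine (1.5 equiv), THF, −78 → −40 °C; AcOH
Reagents that add atoms: (+)-[(8,8-dimethoxycamphoryl)sulfonyl]oxaziridine, CC1(C)[C@@H]2CC[C@]13CS(=O)(=O)N4O[C@@]34C2(OC)OC
Why: Conjugate hydride addition to the isoflavone gives the tetrasubstituted enolate regiospecifically, and Davis asymmetric enolate hydroxylation with the enantiopure N-sulfonyloxaziridine transfers oxygen to the Re face of C3 (priorities C4 > C2 > C1'), the face being fixed by the camphor skeleton of the reagent, which sets the 3R carbinol center.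

Step 6
Reactants: 16 (3R)-5,7-bis(allyloxy)-3-hydroxy-3-[2,4-dimethoxy-3-(3-methylbut-2-en-1-yl)phenyl]chroman-4-one
Product: 17 (3R)-3,5,7-trihydroxy-3-[2,4-dimethoxy-3-(3-methylbut-2-en-1-yl)phenyl]chroman-4-one
Conditions: Pd(PPh3)4 (5 mol %), morpholine (10 equiv), THF, rt
Reagents that add atoms: none
Why: Tsuji–Trost deallylation, in which zerovalent palladium ionizes only the two aryl allyl ethers and morpholine traps the π-allyl complexes, so the C-prenyl group, the methyl ethers and the quaternary 3R carbinol center are untouched under neutral conditions.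

## Compound list

1 | 2,4-dimethoxybenzaldehyde | COc1ccc(C=O)c(OC)c1 | starting material
2 | prenyl bromide (1-bromo-3-methylbut-2-ene) | CC(C)=CCBr | starting material
3 | lithium (2,4-dimethoxyphenyl)(4-methylpiperazin-1-yl)methanolate | COc1ccc(C(O[Li])N2CCN(C)CC2)c(OC)c1 | intermediate
4 | lithium (3-lithio-2,4-dimethoxyphenyl)(4-methylpiperazin-1-yl)methanolate | COc1ccc(C(O[Li])N2CCN(C)CC2)c(OC)c1[Li] | intermediate
5 | lithium [2,4-dimethoxy-3-(3-methylbut-2-en-1-yl)phenyl](4-methylpiperazin-1-yl)methanolate | COc1ccc(C(O[Li])N2CCN(C)CC2)c(OC)c1CC=C(C)C | intermediate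
6 | 2,4-dimethoxy-3-(3-methylbut-2-en-1-yl)benzaldehyde | COc1ccc(C=O)c(OC)c1CC=C(C)C | intermediate
7 | 2,4,6-trihydroxyacetophenone | CC(=O)c1c(O)cc(O)cc1O | starting material
8 | allyl bromide | C=CCBr | starting material
9 | 1-[2-hydroxy-4,6-bis(prop-2-en-1-yloxy)phenyl]ethan-1-one | CC(=O)c1c(O)cc(OCC=C)cc1OCC=C | intermediate
10 | (E)-1-[2-hydroxy-4,6-bis(allyloxy)phenyl]-3-[2,4-dimethoxy-3-(3-methylbut-2-en-1-yl)phenyl]prop-2-en-1-one (chalcone) | O=C(/C=C/c1ccc(OC)c(CC=C(C)C)c1OC)c1c(O)cc(OCC=C)cc1OCC=C | intermediate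
11 | (±)-5,7-bis(allyloxy)-2-[2,4-dimethoxy-3-(3-methylbut-2-en-1-yl)phenyl]chroman-4-one (flavanone, racemate) | O=C1CC(c2ccc(OC)c(CC=C(C)C)c2OC)Oc2cc(OCC=C)cc(OCC=C)c21 | intermediate
12 | (±)-5,7-bis(allyloxy)-2-[2,4-dimethoxy-3-(3-methylbut-2-en-1-yl)phenyl]-4-(trimethylsilyloxy)-2H-chromene (racemate) | C[Si](C)(C)OC1=CC(c2ccc(OC)c(CC=C(C)C)c2OC)Oc2cc(OCC=C)cc(OCC=C)c21 | intermediate
13 | (±)-trans-5,7-bis(allyloxy)-2-[2,4-dimethoxy-3-(3-methylbut-2-en-1-yl)phenyl]-3-[phenyl(tosyloxy)iodanyl]chroman-4-one (racemate, relative configuration shown) | O=C1[C@H](I(OS(=O)(=O)c2ccc(C)cc2)c2ccccc2)[C@@H](c2ccc(OC)c(CC=C(C)C)c2OC)Oc2cc(OCC=C)cc(OCC=C)c21 | intermediate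
14 | 5,7-bis(allyloxy)-3-[2,4-dimethoxy-3-(3-methylbut-2-en-1-yl)phenyl]-4H-chromen-4-one (isoflavone) | O=c1c(-c2ccc(OC)c(CC=C(C)C)c2OC)coc2cc(OCC=C)cc(OCC=C)c12 | intermediate
15 | lithium 5,7-bis(allyloxy)-3-[2,4-dimethoxy-3-(3-methylbut-2-en-1-yl)phenyl]-2H-chromen-4-olate | [Li]OC1=C(c2ccc(OC)c(CC=C(C)C)c2OC)COc2cc(OCC=C)cc(OCC=C)c21 | intermediate
16 | (3R)-5,7-bis(allyloxy)-3-hydroxy-3-[2,4-dimethoxy-3-(3-methylbut-2-en-1-yl)phenyl]chroman-4-one | COc1ccc([C@@]2(O)COc3cc(OCC=C)cc(OCC=C)c3C2=O)c(OC)c1CC=C(C)C | intermediate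
17 | (3R)-3,5,7-trihydroxy-3-[2,4-dimethoxy-3-(3-methylbut-2-en-1-yl)phenyl]chroman-4-one (CNP0269650.1) | COc1ccc([C@@]2(O)COc3cc(O)cc(O)c3C2=O)c(OC)c1CC=C(C)C | target

## Step count and risks

Total steps: 6 (steps 1 and 2 run in parallel). Longest linear sequence: 5 steps (1 → 6 → 11 → 14 → 16 → 17).

**Step 4, the aryl shift, is the most likely to fail.** The trivalent iodine reagent may also attack the electron-rich ring A, the intermediate may be captured by tosylate, or silylation may open ring C. The fallback sets out from flavanone 11 and replaces the iodine oxidant by a halide leaving group. Silyl enol ether 12 is brominated with NBS (THF, −78 °C), where the enol ether again outruns the alkenes, to give (±)-trans-5,7-bis(allyloxy)-3-bromo-2-[2,4-dimethoxy-3-(3-methylbut-2-en-1-yl)phenyl]chroman-4-one F2. AgOTf with 2,6-di-tert-butylpyridine in CH2Cl2 (−20 °C → rt) then abstracts bromide with participation of the anti aryl group, and the same 2,3-shift and loss of H3 follow. The fallback comes back to the route at isoflavone 14.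

**Step 5, the tandem reduction and hydroxylation, is second.** The boron-associated lithium enolate may be hydroxylated with low or reversed selectivity, or sluggishly. The fallback sets out from isoflavone 14 and takes the chirality from a catalyst instead of a stoichiometric reagent. LiBH(s-Bu)3 (THF, −78 °C) with NH4Cl quench gives (±)-5,7-bis(allyloxy)-3-[2,4-dimethoxy-3-(3-methylbut-2-en-1-yl)phenyl]chroman-4-one F3. This is hydroxylated under phase-transfer catalysis with O2, P(OEt)3, 50 % aqueous KOH and toluene at 0 °C, using 10 mol % of an N-(9-anthracenylmethyl) cinchona alkaloid ammonium salt. The cinchonine- or cinchonidine-derived catalyst is chosen to give 3R. The fallback comes back to the route at 16.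

**Step 1, the one-pot prenylation, is third.** Lithiation of the masked aldehyde may be incomplete, or alkylation may be poor in the presence of the amino alkoxide. The fallback sets out from prenyl bromide 2 and reverses the order of bond formation, with commercial 1,3-dimethoxybenzene in place of 1. 1,3-Dimethoxybenzene is lithiated at C2 (n-BuLi, THF, 0 °C → rt) and alkylated with 2 to give 1,3-dimethoxy-2-(3-methylbut-2-en-1-yl)benzene F1. Vilsmeier–Haack formylation (POCl3, DMF, 0 → 50 °C; aqueous NaOAc) then attacks the only activated position, para to one methoxy group and ortho to the other. The fallback comes back to the route at aldehyde 6.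

## Further compounds

F1 | step 1 | 1,3-dimethoxy-2-(3-methylbut-2-en-1-yl)benzene | COc1cccc(OC)c1CC=C(C)C
F2 | step 4 | (±)-trans-5,7-bis(allyloxy)-3-bromo-2-[2,4-dimethoxy-3-(3-methylbut-2-en-1-yl)phenyl]chroman-4-one (racemate, relative configuration shown) | O=C1[C@H](Br)[C@@H](c2ccc(OC)c(CC=C(C)C)c2OC)Oc2cc(OCC=C)cc(OCC=C)c21
F3 | step 5 | (±)-5,7-bis(allyloxy)-3-[2,4-dimethoxy-3-(3-methylbut-2-en-1-yl)phenyl]chroman-4-one (racemate) | O=C1C(c2ccc(OC)c(CC=C(C)C)c2OC)COc2cc(OCC=C)cc(OCC=C)c21
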